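**Plan**

Numbering: C1 ketone, C2=C3, C4 (=C15H2), C5 ether CH, C6 lactone CH–O, C7, C8 carbinol, C9, C10 (CH3, ether O), C11(=C13)–C12 lactone; ring A = O, C10, C1, C2, C3, C4, C5; ring B = O, C5, C6, C7, C8, C9, C10.
Enabling feature: C10 is the quaternary ether carbon, bonded to the C1 carbonyl and β to oxygenated C8. With C8 as a ketone, C10 is the β-carbon of a cyclic β-alkoxy enone in ring B and can capture a C1 acyl radical delivered from C5 through C4–C3–C2.
Retrosynthesis: remove C2=C3, the C11=C13 methylene (to CH2OSi) and the angelate; cut C1–C10 (ring A); cut O–C10 (ring B); cut C8–C9 and C4–C5; cut C7–C8 and C11–C13 back to a butenolide.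
Forward: butenolide to the all-trans lactone; C5 arm by Nozaki–Hiyama–Kishi coupling; ring B by 7-endo closure onto a C8 ynone; ring A by radical bridging; then C8 reduction and acylation, methylene lactone, C2=C3.
Stereochemistry: C6 from (S)-5-(hydroxymethyl)butenolide; C7 by anti conjugate addition; C5 by CBS reduction in the Felkin–Anh sense; C10 by the tether from C5; C8 by hydride attack anti to C7–C11.

Key step: step 19

Remark: the C11 configuration carried from step 5 to step 22 (CH2OSi trans to C8) is a placeholder that step 23 erases, and both C5 epimers from step 12 are used because step 13 removes that centre.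

Step 1
Reactants: 1 pent-4-ynoic acid
Product: 2 4-iodopent-4-enoic acid
Conditions: NaI, Me3SiCl, H2O (0.5 equiv), MeCN, rt
Reagents that add atoms: sodium iodide, [Na+].[I-]
Why: Hydroiodination: HI generated in the flask adds to the terminal alkyne in the Markovnikov sense and gives the 2-iodo-1-alkene that later serves as the C4 nucleophile.

Step 2
Reactants: 2 4-iodopent-4-enoic acid
Product: 3 tert-butyl 4-iodopent-4-enoate
Conditions: Cl3CC(=NH)O-t-Bu, BF3·OEt2 (cat.), CH2Cl2/cyclohexane, rt
Reagents that add atoms: tert-butyl 2,2,2-trichloroacetimidate, CC(C)(C)OC(=N)C(Cl)(Cl)Cl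
Why: Acid-catalysed tert-butylation of the acid by the imidate gives an ester bulky enough to resist the organochromium and alkynyl Grignard reagents used later.

Step 3
Reactants: 4 (S)-5-(hydroxymethyl)furan-2(5H)-one
Product: 5 (S)-5-[(tert-butyldimethylsilyloxy)methyl]furan-2(5H)-one
Conditions: t-BuMe2SiCl, imidazole, CH2Cl2, 0 °C to rt
Reagents that add atoms: tert-butyldimethylsilyl chloride, CC(C)(C)[Si](C)(C)Cl
Why: Silylation of the primary alcohol; the silyloxymethyl group on C6 then shields one face of the butenolide.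

Step 4
Reactants: 5 (S)-5-[(tert-butyldimethylsilyloxy)methyl]furan-2(5H)-one
Product: 7 (4R,5S)-5-[(tert-butyldimethylsilyloxy)methyl]-4-vinyldihydrofuran-2(3H)-one, via silyl ketene acetal 6 (not isolated)
Conditions: CH2=CHMgBr, CuBr·SMe2 (10 mol %), Me3SiCl, THF, −78 °C; then aq. NH4Cl
Reagents that add atoms: vinylmagnesium bromide, C=C[Mg]Br
Why: Copper-catalysed, silyl chloride-accelerated conjugate addition of the vinyl Grignard reagent occurs anti to the C6 silyloxymethyl group and sets C7 trans to C6; work-up hydrolyses the ketene acetal.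

Step 5
Reactants: 7 (4R,5S)-5-[(tert-butyldimethylsilyloxy)methyl]-4-vinyldihydrofuran-2(3H)-one
Product: 8 (3R,4S,5S)-5-[(tert-butyldimethylsilyloxy)methyl]-3-(hydroxymethyl)-4-vinyldihydrofuran-2(3H)-one
Conditions: LiN(i-Pr)2, THF, −78 °C; CH2O (gas), −78 to −40 °C; aq. NH4Cl
Reagents that add atoms: formaldehyde, C=O
Why: Aldol hydroxymethylation of the lithium lactone enolate with monomeric formaldehyde occurs anti to the C7 vinyl group, so C13 is installed trans to C8.

Step 6
Reactants: 8 (3R,4S,5S)-5-[(tert-butyldimethylsilyloxy)methyl]-3-(hydroxymethyl)-4-vinyldihydrofuran-2(3H)-one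
Product: 9 (3R,4S,5S)-5-[(tert-butyldimethylsilyloxy)methyl]-3-[(tert-butyldiphenylsilyloxy)methyl]-4-vinyldihydrofuran-2(3H)-one
Conditions: t-BuPh2SiCl, imidazole, DMF, rt
Reagents that add atoms: tert-butyldiphenylsilyl chloride, CC(C)(C)[Si](Cl)(c1ccccc1)c1ccccc1
Why: Silylation with the more acid-stable silyl group masks the future C13 methylene and allows the other silyl ether to be removed selectively in step 10.

Step 7
Reactants: 9 (3R,4S,5S)-5-[(tert-butyldimethylsilyloxy)methyl]-3-[(tert-butyldiphenylsilyloxy)methyl]-4-vinyldihydrofuran-2(3H)-one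
Product: 10 C8 aldehyde (9 with CHO in place of vinyl on C7, all-trans lactone)
Conditions: O3, CH2Cl2, −78 °C; then PPh3
Reagents that add atoms: ozone, [O-][O+]=O
Why: Ozonolysis with reductive work-up cleaves the only alkene to the C8 aldehyde, and C7 holds its configuration because the all-trans arrangement is the stable one.

Step 8
Reactants: 10 C8 aldehyde
Product: 11 C8 carboxylic acid (CO2H on C7 of the all-trans lactone)
Conditions: NaClO2, NaH2PO4, 2-methylbut-2-ene, t-BuOH/H2O, rt
Reagents that add atoms: sodium chlorite, [Na+].[O-]Cl=O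
Why: Pinnick oxidation converts the aldehyde to the acid under buffered conditions that neither epimerise C7 nor open the lactone.

Step 9
Reactants: 11 C8 carboxylic acid
Product: 12 C8 Weinreb amide (N-methoxy-N-methyl amide on C7)
Conditions: MeNH(OMe)·HCl, EDC·HCl, N-methylmorpholine, DMAP (cat.), CH2Cl2, 0 °C to rt
Reagents that add atoms: N,O-dimethylhydroxylamine hydrochloride, CNOC.Cl
Why: Carbodiimide amide coupling stores C8 as a Weinreb amide, a latent ketone that survives the C5 chemistry.

Step 10
Reactants: 12 C8 Weinreb amide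
Product: 13 C5 alcohol (free hydroxymethyl on C6)
Conditions: HF·pyridine, pyridine, THF, 0 °C
Reagents that add atoms: none
Why: Buffered fluoride desilylation removes the primary tert-butyldimethylsilyl ether much faster than the tert-butyldiphenylsilyl ether.

Step 11
Reactants: 13 C5 alcohol
Product: 14 C5 aldehyde (formyl group on C6)
Conditions: Dess–Martin periodinane, CH2Cl2, rt
Reagents that add atoms: none
Why: Dess–Martin oxidation gives the α-acyloxy aldehyde under non-basic conditions, to be used at once.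

Step 12
Reactants: 14 C5 aldehyde; 3 tert-butyl 4-iodopent-4-enoate
Product: 15 allylic alcohol (C6 bears CH(OH)–C(=CH2)–CH2CH2CO2-t-Bu, both C5 epimers)
Conditions: CrCl2 (4 equiv), NiCl2 (2 mol %), DMF, rt
Reagents that add atoms: none
Why: Nozaki–Hiyama–Kishi coupling forms C4–C5 by addition of the alkenylchromium reagent to the aldehyde while lactone, Weinreb amide and ester are left alone; C5 is not controlled here because step 13 removes it.

Step 13
Reactants: 15 allylic alcohol (both C5 epimers)
Product: 16 C5 enone (C6 bears C(=O)–C(=CH2)–CH2CH2CO2-t-Bu)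
Conditions: Dess–Martin periodinane, CH2Cl2, 0 °C to rt
Reagents that add atoms: none
Why: Dess–Martin oxidation converges both epimers on one α-methylene ketone, which is used without storage.

Step 14
Reactants: 16 C5 enone
Product: 17 (5S)-allylic alcohol (C5–O syn to C6–O)
Conditions: (S)-2-methyl-CBS-oxazaborolidine (20 mol %), catecholborane, toluene, −78 °C
Reagents that add atoms: none
Why: Corey–Bakshi–Shibata reduction delivers hydride 1,2 with the 2-substituted vinyl group as the larger substituent and should give 5S; the Felkin–Anh preference of the α-acyloxy centre C6 (hydride anti to C6–O) points the same way.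

Step 15
Reactants: 17 (5S)-allylic alcohol; 18 prop-1-ynylmagnesium bromide
Product: 19 hydroxy ynone (C7 bears C(=O)–C≡C–CH3, C5 hydroxyl free)
Conditions: 18 (3 equiv), THF, −20 to 0 °C; aq. NH4Cl
Reagents that add atoms: none
Why: Weinreb ketone synthesis: the alkynyl Grignard reagent adds once to the amide through the chelated tetrahedral adduct (one equivalent is spent on the C5 hydroxyl), and the α-branched lactone and tert-butyl ester should react more slowly at this temperature.

Step 16
Reactants: 19 hydroxy ynone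
Product: 20 lactone-fused oxepenone tert-butyl ester (ring B closed; C8 ketone, C9=C10 enol ether)
Conditions: Ph3PAuCl (5 mol %), AgOSO2CF3 (5 mol %), CH2Cl2, rt
Reagents that add atoms: none
Why: π-Acid-catalysed intramolecular oxa-Michael addition of the C5 hydroxyl to the ynone β-carbon C10 closes ring B in the 7-endo-dig mode, the homologue of the 6-endo closure of β-hydroxy ynones to dihydropyranones; C5 is retained.

Step 17
Reactants: 20 lactone-fused oxepenone tert-butyl ester
Product: 21 oxepenone acid (C1 CO2H)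
Conditions: CF3CO2H/CH2Cl2 (1:4), 0 °C
Reagents that add atoms: none
Why: Anhydrous acidolysis removes the tert-butyl group as isobutene and should leave the vinylogous ester, the lactone and the silyl ether intact.

Step 18
Reactants: 21 oxepenone acid
Product: 22 Se-phenyl selenoester (C1)
Conditions: (PhSe)2, PBu3, CH2Cl2, rt
Reagents that add atoms: diphenyl diselenide, c1ccc(cc1)[Se][Se]c1ccccc1
Why: Phosphine-mediated selenoesterification of the acid with the diselenide proceeds under neutral conditions and installs the acyl radical precursor.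

Step 19
Reactants: 22 Se-phenyl selenoester
Product: 23 bridged 1,8-diketone (C1–C10 bond formed, C10 quaternary)
Conditions: (Me3Si)3SiH (1.5 equiv) and AIBN (0.3 equiv) by syringe pump, benzene (0.005 M), 80 °C
Reagents that add atoms: none
Why: Proposed new method: The silyl radical abstracts the phenylseleno group and the nucleophilic C1 acyl radical adds to C10, the β-carbon of the cyclic β-alkoxy enone; the resulting C9 radical, α to the C8 ketone, takes hydrogen from the silane and carries the chain. The closest known reactions are acyl radical cyclisations of selenoesters onto enones and onto β-alkoxyacrylates that give cyclic ether ketones; new here are the fully substituted acceptor carbon held in a ring and the bridged outcome. Ring A (O, C10, C1, C2, C3, C4, C5) closes in the 7-exo-trig mode and completes the 11-oxabicyclo[4.4.1]undecane core. The one new stereocentre, C10, is set by the tether: the arm on C5 reaches C10 only across the ring oxygen from its own face, so C1 becomes cis to C4 and the methyl group points outward (10S). The step needs attack at C10 rather than C9 and ring closure ahead of hydrogen transfer to the acyl radical: the polarity match between acyl radical and enone β-carbon secures the first, and the slow hydrogen donor at high dilution, together with the reluctance of a primary acyl radical to lose CO at 80 °C, secures the second.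

Step 20
Reactants: 23 bridged 1,8-diketone
Product: 24 (8R)-alcohol (C8 hydroxyl cis to C11, C1 ketone kept)
Conditions: LiBH(s-Bu)3 (1.1 equiv), THF, −78 °C; aq. NH4Cl
Reagents that add atoms: none
Why: Bulky trialkylborohydride reduction: hydride should reach C8 from the face of C7–H, anti to the C7–C11 bond and away from the C10 methyl group, to give 8R, while the C1 ketone beside quaternary C10 and the lactone stay untouched at −78 °C.

Step 21
Reactants: 24 (8R)-alcohol; 25 angelic acid
Product: 27 8-O-angelate, via mixed anhydride 26 (not isolated)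
Conditions: 2,4,6-Cl3C6H2COCl, Et3N, toluene, rt; then 24, 80 °C
Reagents that add atoms: none
Why: Yamaguchi-type esterification through the mixed anhydride, run without DMAP, acylates the hindered C8 alcohol without isomerising the angelate to the tiglate.

Step 22
Reactants: 27 8-O-angelate
Product: 28 C13 alcohol
Conditions: HF·pyridine, THF, 0 °C to rt
Reagents that add atoms: none
Why: Fluoride cleavage of the primary silyl ether under mildly acidic conditions spares the angelate, the lactone and the ketone.

Step 23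
Reactants: 28 C13 alcohol
Product: 30 α-methylene lactone (2,3-dihydro target), via mesylate 29 (not isolated)
Conditions: MsCl, Et3N, CH2Cl2, 0 °C; then DBU, rt
Reagents that add atoms: none
Why: Mesylation and base-induced β-elimination (E1cB through the lactone enolate) unveil the C11=C13 methylene and erase the C11 centre.

Step 24
Reactants: 30 α-methylene lactone
Product: 32 target CNP0282559.1, via trimethylsilyl enol ether 31 (not isolated)
Conditions: Me3SiOSO2CF3, Et3N, CH2Cl2, 0 °C; then Pd(OAc)2, MeCN, rt
Reagents that add atoms: none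
Why: Saegusa–Ito oxidation: the C1 ketone can enolise only toward C2 because C10 is quaternary, and Pd(OAc)2 dehydrogenates the silyl enol ether to the C2=C3 enone conjugated with the C4 methylene.

**Compound list**

1 | pent-4-ynoic acid | C#CCCC(=O)O | starting material
2 | 4-iodopent-4-enoic acid | C=C(I)CCC(=O)O | intermediate
3 | tert-butyl 4-iodopent-4-enoate | C=C(I)CCC(=O)OC(C)(C)C | intermediate
4 | (S)-5-(hydroxymethyl)furan-2(5H)-one | O=C1C=C[C@@H](CO)O1 | starting material
5 | (S)-5-[(tert-butyldimethylsilyloxy)methyl]furan-2(5H)-one | O=C1C=C[C@@H](CO[Si](C)(C)C(C)(C)C)O1 | intermediate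
6 | silyl ketene acetal: 2,3-trans-2-[(tert-butyldimethylsilyloxy)methyl]-5-(trimethylsilyloxy)-3-vinyl-2,3-dihydrofuran | C[Si](C)(C)OC1=C[C@H](C=C)[C@@H](CO[Si](C)(C)C(C)(C)C)O1 | intermediate
7 | (4R,5S)-5-[(tert-butyldimethylsilyloxy)methyl]-4-vinyldihydrofuran-2(3H)-one | O=C1C[C@H](C=C)[C@@H](CO[Si](C)(C)C(C)(C)C)O1 | intermediate
8 | (3R,4S,5S)-5-[(tert-butyldimethylsilyloxy)methyl]-3-(hydroxymethyl)-4-vinyldihydrofuran-2(3H)-one | O=C1[C@@H](CO)[C@H](C=C)[C@@H](CO[Si](C)(C)C(C)(C)C)O1 | intermediate
9 | (3R,4S,5S)-5-[(tert-butyldimethylsilyloxy)methyl]-3-[(tert-butyldiphenylsilyloxy)methyl]-4-vinyldihydrofuran-2(3H)-one | O=C1[C@@H](CO[Si](c2ccccc2)(c2ccccc2)C(C)(C)C)[C@H](C=C)[C@@H](CO[Si](C)(C)C(C)(C)C)O1 | intermediate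
10 | C8 aldehyde: 2-[(tert-butyldimethylsilyloxy)methyl]-4-[(tert-butyldiphenylsilyloxy)methyl]-5-oxotetrahydrofuran-3-carbaldehyde, all-trans | O=C1[C@@H](CO[Si](c2ccccc2)(c2ccccc2)C(C)(C)C)[C@H](C=O)[C@@H](CO[Si](C)(C)C(C)(C)C)O1 | intermediate
11 | C8 carboxylic acid: the corresponding tetrahydrofuran-3-carboxylic acid, all-trans | O=C1[C@@H](CO[Si](c2ccccc2)(c2ccccc2)C(C)(C)C)[C@H](C(=O)O)[C@@H](CO[Si](C)(C)C(C)(C)C)O1 | intermediate
12 | C8 Weinreb amide: N-methoxy-N-methyl amide of 11 | O=C1[C@@H](CO[Si](c2ccccc2)(c2ccccc2)C(C)(C)C)[C@H](C(=O)N(C)OC)[C@@H](CO[Si](C)(C)C(C)(C)C)O1 | intermediate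
13 | C5 alcohol: 12 with free hydroxymethyl on C6 | O=C1[C@@H](CO[Si](c2ccccc2)(c2ccccc2)C(C)(C)C)[C@H](C(=O)N(C)OC)[C@@H](CO)O1 | intermediate
14 | C5 aldehyde: formyl group on C6 | O=C1[C@@H](CO[Si](c2ccccc2)(c2ccccc2)C(C)(C)C)[C@H](C(=O)N(C)OC)[C@@H](C=O)O1 | intermediate
15 | allylic alcohol: C6 bears CH(OH)–C(=CH2)–CH2CH2CO2-t-Bu, both C5 epimers | O=C1[C@@H](CO[Si](c2ccccc2)(c2ccccc2)C(C)(C)C)[C@H](C(=O)N(C)OC)[C@@H](C(O)C(=C)CCC(=O)OC(C)(C)C)O1 | intermediate
16 | C5 enone: C6 bears C(=O)–C(=CH2)–CH2CH2CO2-t-Bu | O=C1[C@@H](CO[Si](c2ccccc2)(c2ccccc2)C(C)(C)C)[C@H](C(=O)N(C)OC)[C@@H](C(=O)C(=C)CCC(=O)OC(C)(C)C)O1 | intermediate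
17 | (5S)-allylic alcohol: C5–O syn to C6–O | O=C1[C@@H](CO[Si](c2ccccc2)(c2ccccc2)C(C)(C)C)[C@H](C(=O)N(C)OC)[C@@H]([C@@H](O)C(=C)CCC(=O)OC(C)(C)C)O1 | intermediate
18 | prop-1-ynylmagnesium bromide | CC#C[Mg]Br | starting material
19 | hydroxy ynone: C7 bears C(=O)–C≡C–CH3, C5 hydroxyl free | O=C1[C@@H](CO[Si](c2ccccc2)(c2ccccc2)C(C)(C)C)[C@H](C(=O)C#CC)[C@@H]([C@@H](O)C(=C)CCC(=O)OC(C)(C)C)O1 | intermediate
20 | lactone-fused oxepenone tert-butyl ester: ring B closed, C8 ketone, C9=C10 enol ether, C5 arm C(=CH2)CH2CH2CO2-t-Bu cis to C6–O | CC(C)(C)[Si](c1ccccc1)(c1ccccc1)OC[C@@H]1C(=O)O[C@H]2[C@H]1C(=O)C=C(C)O[C@H]2C(=C)CCC(=O)OC(C)(C)C | intermediate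
21 | oxepenone acid: 20 with C1 CO2H | CC(C)(C)[Si](c1ccccc1)(c1ccccc1)OC[C@@H]1C(=O)O[C@H]2[C@H]1C(=O)C=C(C)O[C@H]2C(=C)CCC(=O)O | intermediate
22 | Se-phenyl selenoester of 21 (key-step precursor) | CC(C)(C)[Si](c1ccccc1)(c1ccccc1)OC[C@@H]1C(=O)O[C@H]2[C@H]1C(=O)C=C(C)O[C@H]2C(=C)CCC(=O)[Se]c1ccccc1 | intermediate
23 | bridged 1,8-diketone: 11-oxabicyclo[4.4.1]undecane core fused to the lactone, C10 quaternary with C1 cis to C4 | CC(C)(C)[Si](c1ccccc1)(c1ccccc1)OC[C@@H]1C(=O)O[C@H]2[C@H]1C(=O)C[C@]1(C)O[C@H]2C(=C)CCC1=O | intermediate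
24 | (8R)-alcohol: 23 with C8 hydroxyl cis to C11 | CC(C)(C)[Si](c1ccccc1)(c1ccccc1)OC[C@@H]1C(=O)O[C@H]2[C@H]1[C@H](O)C[C@]1(C)O[C@H]2C(=C)CCC1=O | intermediate
25 | angelic acid, (Z)-2-methylbut-2-enoic acid | C/C=C(/C)C(=O)O | starting material
26 | mixed anhydride: (Z)-2-methylbut-2-enoic 2,4,6-trichlorobenzoic anhydride | C/C=C(/C)C(=O)OC(=O)c1c(Cl)cc(Cl)cc1Cl | intermediate
27 | 8-O-angelate of 24 | CC(C)(C)[Si](c1ccccc1)(c1ccccc1)OC[C@@H]1C(=O)O[C@H]2[C@H]1[C@H](OC(=O)/C(C)=C\C)C[C@]1(C)O[C@H]2C(=C)CCC1=O | intermediate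
28 | C13 alcohol: 27 without the silyl group | OC[C@@H]1C(=O)O[C@H]2[C@H]1[C@H](OC(=O)/C(C)=C\C)C[C@]1(C)O[C@H]2C(=C)CCC1=O | intermediate
29 | C13 mesylate of 28 | CS(=O)(=O)OC[C@@H]1C(=O)O[C@H]2[C@H]1[C@H](OC(=O)/C(C)=C\C)C[C@]1(C)O[C@H]2C(=C)CCC1=O | intermediate
30 | α-methylene lactone with saturated C2–C3 (2,3-dihydro target) | C=C1C(=O)O[C@H]2[C@H]1[C@H](OC(=O)/C(C)=C\C)C[C@]1(C)O[C@H]2C(=C)CCC1=O | intermediate
31 | C1 trimethylsilyl enol ether of 30 (C1=C2) | C=C1C(=O)O[C@H]2[C@H]1[C@H](OC(=O)/C(C)=C\C)C[C@]1(C)O[C@H]2C(=C)CC=C1O[Si](C)(C)C | intermediate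
32 | CNP0282559.1, (5S,6S,7R,8R,10S) in the numbering above | C=C1C(=O)O[C@H]2[C@H]1[C@H](OC(=O)/C(C)=C\C)C[C@]1(C)O[C@H]2C(=C)C=CC1=O | target

**Totals**

Total step count: 24. Longest linear sequence: 22 steps (steps 3 to 24, from 4); steps 1 and 2 make the side-chain fragment 3.

**Steps most likely to fail**

Step 19 (Proposed new method). The acyl radical may be reduced to the aldehyde before the arm folds across the ring oxygen, because C10 is fully substituted and carries a donor oxygen, or the bridged transition state may be too strained. The fallback uses known chemistry and sets out from selenoester 22. Reduction with Bu3SnH and catalytic Pd(PPh3)4 should give the C1 aldehyde F1. SmI2 with MeOH in THF should then effect the ketyl–olefin reductive cyclisation onto the β-alkoxy enone, the reaction type routinely used to close oxepanes, and give the C1 carbinol F2 with the C1–C10 bond in place. Dess–Martin oxidation of F2 comes back to diketone 23.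

Step 16. The 7-endo closure may be slow, so that 6-exo attack at C9, intermolecular addition or β-elimination of the lactone oxygen from the β-acyloxy ynone competes. The fallback sets out from hydroxy ynone 19. Diethylamine in ethanol should add to the ynone and give the vinylogous amide F3. Camphorsulfonic acid in toluene at 60 °C should then let the C5 hydroxyl displace the amine by addition–elimination, which comes back to oxepenone 20.

Step 20. Facial selectivity at C8 may be poor or reversed, and reduction at C1 may compete. The fallback sets out from diketone 23. If hydride enters from the other face, the reduction (with the same reagent or with NaBH4 in MeOH at −78 °C) gives the 8-epi alcohol F4. Mitsunobu inversion with chloroacetic acid, PPh3 and diisopropyl azodicarboxylate should give the 8R chloroacetate F5. Thiourea with NaHCO3 in ethanol removes the chloroacetyl group and comes back to alcohol 24.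

**Further compounds**

F1 | step 19 | C1 aldehyde (22 with CHO in place of the selenoester) | CC(C)(C)[Si](c1ccccc1)(c1ccccc1)OC[C@@H]1C(=O)O[C@H]2[C@H]1C(=O)C=C(C)O[C@H]2C(=C)CCC=O
F2 | step 19 | C1 carbinol (23 with CH–OH at C1, either C1 epimer) | CC(C)(C)[Si](c1ccccc1)(c1ccccc1)OC[C@@H]1C(=O)O[C@H]2[C@H]1C(=O)C[C@]1(C)O[C@H]2C(=C)CCC1O
F3 | step 16 | vinylogous amide (19 with (E)-C(=O)–CH=C(CH3)–NEt2 on C7) | O=C1[C@@H](CO[Si](c2ccccc2)(c2ccccc2)C(C)(C)C)[C@H](C(=O)/C=C(\C)N(CC)CC)[C@@H]([C@@H](O)C(=C)CCC(=O)OC(C)(C)C)O1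
F4 | step 20 | 8-epi alcohol (8S epimer of 24) | CC(C)(C)[Si](c1ccccc1)(c1ccccc1)OC[C@@H]1C(=O)O[C@H]2[C@H]1[C@@H](O)C[C@]1(C)O[C@H]2C(=C)CCC1=O
F5 | step 20 | 8R chloroacetate (chloroacetyl ester of 24) | CC(C)(C)[Si](c1ccccc1)(c1ccccc1)OC[C@@H]1C(=O)O[C@H]2[C@H]1[C@H](OC(=O)CCl)C[C@]1(C)O[C@H]2C(=C)CCC1=O
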